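## Structural features

The target is a biflavonoid in which two C15 units are joined by one diaryl ether. One unit is a (2S)-5-hydroxy-7-methoxyflavanone (benzo ring A, dihydropyranone ring C, 2-aryl ring B) and the other a 5,7,4'-trihydroxyflavone (benzo ring D, pyranone ring E, 2-aryl ring F); the ether runs from C4' of ring B to C3' of ring F. C2 of ring C is the only stereocentre and has no stereogenic neighbour. It is benzylic, carries the ring oxygen and lies β to the C4 carbonyl, so base reopens ring C by E1cB to an achiral 2'-hydroxychalcone and racemises it. Ring C is therefore fragile toward base, the four free phenols toward oxidation and the C2=C3 bond of ring E toward reduction, whereas the diaryl ether and the aryl methyl ether are sturdy. The real difficulty is to set C2 late and as one enantiomer through a reversible C–O closure, in a molecule that already holds the flavone half and in which only O7 of ring A, out of five phenolic oxygens, is methylated. In ring A the oxygens sit on alternate carbons (C5, C7, C8a), C7 bears the methyl ether, and C4a, between the two free oxygens, bears the acyl carbon C4. This is the folding pattern of a triketide, and the same six carbons with the same methylated oxygen are present, masked as a lactone, in 4-methoxy-6-methyl-2-pyranone once its methyl group has been acylated by a cinnamoyl unit; the key step uses this and closes ring A by joining C4a to C8a.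

## Logic of the disconnections

17 to 16: the four benzyl–oxygen bonds (O5 of ring A, O5 and O7 of ring D, O4' of ring F) are cut. Every phenol except the one that closes ring C has to be masked through the base steps, and one kind of ether allows a single neutral release at the end. The forward step must remove four benzyl groups without epimerising C2, without cleaving the benzylic O1–C2 bond of ring C and without saturating C2=C3 of ring E.

16 to 15: the O1–C2 bond of ring C is cut. This removes the only stereocentre and one ring and leaves an achiral enone with a single free phenol. The forward step is a 6-endo oxa-Michael addition in which a chiral catalyst must choose the face of C2, and the uncatalysed closure has to stay slow.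

15 to 14: one benzyl–oxygen bond on ring A is cut. The two phenols of 14 are equivalent, so no regiocontrol is needed, only mono-selectivity. The forward step relies on the second hydroxyl being locked in a hydrogen bond to the ketone after the first has been alkylated.

14 to 12 (through 13): the C4a–C8a bond is cut and ring A is unfolded to a pyranone-masked triketo ester. Ring A, its oxygen pattern and the position of the methyl ether are thereby traced to one commercial heterocycle. The forward step must fold in the Claisen sense and not the aldol sense, and must tolerate the enone and the flavone.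

12 to 9 and 10 (through 11): the bond between the future C4a and the future C4 is cut. The C6 methyl group of 10 is its vinylogously acidic position, and a Weinreb amide stops cleanly at the ketone stage. The forward step needs 1,2-addition to a cinnamoyl amide and no attack on the flavone.

9 to 7 and 8: the future C2=C3 double bond is cut in the olefination sense. This reduces the side chain to an aryl aldehyde and a two-carbon phosphonate. The forward step must give the E alkene.

7 to 5 and 6: the diaryl ether is cut at the O–C bond on the ring B side. The formyl group needed for the next step is also the group that activates fluoride for substitution. Making the ether after the flavone is finished means that two aldehydes never have to be differentiated. The forward step needs one free phenol only, which 5 provides.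

5 to 4: the O1–C2 bond of ring E and its C2=C3 unsaturation are cut, giving an open 2'-hydroxychalcone. The forward step is an oxidative ring closure that must spare the benzyl ethers and the free phenol on ring F.

4 to 2 and 3: the enone double bond is cut in the aldol sense, giving an acetophenone and an aldehyde. The forward step must work with an aldehyde that carries a free phenol.

2 to 1: two benzyl–oxygen bonds are cut. The forward step must leave the chelated hydroxyl free.

## Other disconnections considered

Alternative 1: The cut is C4–C4a of ring C. In the forward direction n-BuLi would convert the bromo acid A2 into its lithium carboxylate and exchange bromine for lithium at the future C4a; the aryllithium would add to the carboxylate (Parham cycloacylation) and give chromanone A1.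
- In its favour: C2 would be set on an open chain before ring closure, and the ring would close by an irreversible C–C bond formation, so the closure itself could not lose enantiopurity by a retro-oxa-Michael path. Ring A would come from a simple bromophenol unit. On these two points Alternative 1 is the better plan.
- Against it here: A2 needs its benzylic aryl ether made with defined configuration at a carbon that ionises easily (para-aryloxy benzylic). Its aryloxide is also a β-leaving group under strongly basic conditions.
- A1 carries methyl ethers on both O5 and O7, so O5 would later need a selective Lewis-acid demethylation that also threatens the benzyl ether.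
- A1 contains none of rings D to F. After acetal hydrolysis the flavone would have to be built by condensation in strong base and oxidative closure on a molecule that already holds the finished flavanone. Base would reopen and racemise ring C, and an iodine oxidant would dehydrogenate it.
- Structure: the chosen plan carries the complete flavone through and sets C2 in the second-last step; Alternative 1 sets C2 early and then exposes it.
- Mechanism: irreversible carbanion acylation against reversible catalyst-controlled C–O closure. The alternative is safer at the closure and much less safe afterwards.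
- Step economy: reaching A1 would take about as many steps as reaching 14, and five or six more would follow, so it is longer.

Alternative 2: The cut is double, C4a–C8a of ring D and O1–C2 of ring E. In the forward direction Mg(OMe)2 would open hydroxypyranone A4 to a 9-aryl-3,5,7,9-tetraoxononanoate, a Claisen closure would give ring D with an aroylacetyl side chain, and the acid quench would close ring E by cyclodehydration to flavone A3.
- In its favour: it uses the same magnesium-templated folding as the chosen key step and makes two rings in one flask. O5 and O7 of the flavone emerge free, so two benzyl groups fewer are carried; on protecting-group economy at rings D and E it is the better plan.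
- The aryl bromide of A3 is a sturdy handle. A Heck coupling with an acrylic Weinreb amide would reach the cinnamoyl amide stage in one step, which equals the substitution and olefination pair of the chosen plan.
- Against it here: A4 has a free hydroxyl where the chosen precursor has an enol ether, so nothing blocks the carbon next to the ester as an aldol nucleophile. A tetraketide also has more folding modes than a triketide.
- A4 itself needs polyanion acylation chemistry, and the phenols of A3 would have to be masked again before any carbanion step.
- Structure: it addresses the easy half of the molecule, since the flavone is reachable from 2 and 3 in two reliable steps, and leaves ring A and C2 untouched.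
- Mechanism: equal in kind to the chosen key step but with weaker regiocontrol.
- Step economy: no gain, and used together with the chosen key step it would put two polyketide foldings into one route.

Alternative 3: The cut is O1–C2 of ring C, the same bond as in step 9, but on a chalcone that carries a tert-butyl ester on its α-carbon. In the forward direction A6, from Knoevenagel condensation of 7 with β-keto ester A7, would cyclise under a cinchona-derived thiourea to A5. Acid would then remove the tert-butyl ester, and decarboxylation would give 16.
- In its favour: the alkylidene β-keto ester is a much stronger acceptor than the plain enone of 15 and offers the thiourea a two-point binding site. On enantiocontrol this alternative is the better founded of the two.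
- Ring A would be bought and not built. The whole route would need about nine steps against ten, so on step count it is equal or slightly better.
- Against it here: the decarboxylation needs acid and heat on a flavanone whose C2 is benzylic and activated by the para-aryloxy group, at the stage where the enantiopurity has just been set.
- The Knoevenagel condensation joins a hindered 2,6-disubstituted aroylacetate to the poorly soluble 7, and A7 needs a C-acylation of a chelated, hindered acetophenone. The C3 centre of A5 is made only to be discarded.
- Structure: both plans converge at 16.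
- Mechanism: same bond and same catalyst class; the alternative is the more secure version of step 9. The chosen plan instead has no acid and heat step after C2 is set, and it builds ring A from the pyranone.
- Step economy: roughly equal.

Key step: step 7

Remark on the structures: 12 and 14 are used as drawn; the ring-opened enoate 13 has its ester carbon cis to the carbon chain, which by the sequence rule is 2E (the methoxy oxygen outranks C4), and it is written as 2E throughout.

Assumption: the sense of induction of the cinchona thiourea in step 9 has to be fixed by a trial run; the quinidine-derived catalyst is written, and its quinine-derived pseudoenantiomer, N-[3,5-bis(trifluoromethyl)phenyl]-N'-[(8α,9S)-6'-methoxycinchonan-9-yl]thiourea, takes its place if the trial shows 2R.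

## Route

Step 1
Reactants: 1 2',4',6'-trihydroxyacetophenone
Product: 2 1-[2,4-bis(benzyloxy)-6-hydroxyphenyl]ethan-1-one
Conditions: BnBr (2.05 equiv), K2CO3 (2.2 equiv), DMF, rt
Reagents that add atoms: benzyl bromide, BrCc1ccccc1
Why: Williamson ether synthesis; two phenoxides react, and the hydroxyl that stays hydrogen-bonded to the acetyl group is left because its phenoxide is far less nucleophilic.

Step 2
Reactants: 2 1-[2,4-bis(benzyloxy)-6-hydroxyphenyl]ethan-1-one, 3 4-(benzyloxy)-3-hydroxybenzaldehyde
Product: 4 (2E)-1-[2,4-bis(benzyloxy)-6-hydroxyphenyl]-3-[4-(benzyloxy)-3-hydroxyphenyl]prop-2-en-1-one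
Conditions: KOH (50% aq., 15 equiv), EtOH/THF, rt; then 1 M HCl, 0 °C
Reagents that add atoms: none
Why: Claisen–Schmidt condensation (aldol addition, then E1cB loss of water to the E enone); the phenoxide of 3 is meta to the formyl group and cannot delocalise its charge into it, so the aldehyde stays electrophilic, and in strong base the product remains open as its phenoxide.

Step 3
Reactants: 4 (2E)-1-[2,4-bis(benzyloxy)-6-hydroxyphenyl]-3-[4-(benzyloxy)-3-hydroxyphenyl]prop-2-en-1-one
Product: 5 5,7-bis(benzyloxy)-2-[4-(benzyloxy)-3-hydroxyphenyl]-4H-chromen-4-one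
Conditions: I2 (10 mol%), DMSO, 120 °C; aq. Na2S2O3 work-up
Reagents that add atoms: none
Why: iodine-catalysed oxidative cyclisation of a 2'-hydroxychalcone with DMSO as terminal oxidant; the chelated phenol closes ring E by oxa-Michael addition, iodination at C3 and loss of HI give the flavone, and DMSO returns HI to I2. Free phenols of the 3-hydroxy-4-alkoxy type on the 2-aryl ring are known to survive iodine-mediated flavone formation.

Step 4
Reactants: 5 5,7-bis(benzyloxy)-2-[4-(benzyloxy)-3-hydroxyphenyl]-4H-chromen-4-one, 6 4-fluorobenzaldehyde
Product: 7 4-{2-(benzyloxy)-5-[5,7-bis(benzyloxy)-4-oxo-4H-chromen-2-yl]phenoxy}benzaldehyde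
Conditions: K2CO3 (2 equiv), DMF, 110 °C
Reagents that add atoms: none
Why: nucleophilic aromatic substitution by addition–elimination; the para formyl group stabilises the Meisenheimer intermediate and fluoride leaves. 5 has only one phenol, and the flavone and benzyl ethers are inert to carbonate.

Step 5
Reactants: 7 4-{2-(benzyloxy)-5-[5,7-bis(benzyloxy)-4-oxo-4H-chromen-2-yl]phenoxy}benzaldehyde, 8 diethyl {2-[methoxy(methyl)amino]-2-oxoethyl}phosphonate
Product: 9 (2E)-3-(4-{2-(benzyloxy)-5-[5,7-bis(benzyloxy)-4-oxo-4H-chromen-2-yl]phenoxy}phenyl)-N-methoxy-N-methylprop-2-enamide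
Conditions: NaH (1.3 equiv), 8 (1.3 equiv), THF, 0 °C; then 7 in THF/DMF, 0 °C → rt
Reagents that add atoms: none
Why: Horner–Wadsworth–Emmons olefination with a stabilised phosphonate carbanion, which gives the E alkene; the flavone carbonyl is a vinylogous ester and does not compete with the aldehyde.

Step 6
Reactants: 10 4-methoxy-6-methyl-2H-pyran-2-one, 9 (2E)-3-(4-{2-(benzyloxy)-5-[5,7-bis(benzyloxy)-4-oxo-4H-chromen-2-yl]phenoxy}phenyl)-N-methoxy-N-methylprop-2-enamide
Product: 12 6-[(3E)-4-(4-{2-(benzyloxy)-5-[5,7-bis(benzyloxy)-4-oxo-4H-chromen-2-yl]phenoxy}phenyl)-2-oxobut-3-en-1-yl]-4-methoxy-2H-pyran-2-one, via lithiated pyranone 11 (not isolated)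
Conditions: 10 (2.2 equiv), LiN(i-Pr)2 (2.1 equiv), THF, −78 °C; then 9 in THF, −78 → −40 °C; 1 M HCl, −40 → 0 °C
Reagents that add atoms: none
Why: lateral (vinylogous) lithiation of the C6 methyl group of the pyranone, then acylation by the Weinreb amide; the N-methoxy chelate holds the tetrahedral adduct until the quench, so the ketone is not attacked a second time, and hard lithium carbanions add 1,2 to cinnamoyl Weinreb amides. The amide base is fully consumed by the excess of 10 before 9 is added, which protects the flavone.

Step 7
Reactants: 12 6-[(3E)-4-(4-{2-(benzyloxy)-5-[5,7-bis(benzyloxy)-4-oxo-4H-chromen-2-yl]phenoxy}phenyl)-2-oxobut-3-en-1-yl]-4-methoxy-2H-pyran-2-one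
Product: 14 (2E)-3-(4-{2-(benzyloxy)-5-[5,7-bis(benzyloxy)-4-oxo-4H-chromen-2-yl]phenoxy}phenyl)-1-(2,6-dihydroxy-4-methoxyphenyl)prop-2-en-1-one, via ring-opened methyl enoate 13 (not isolated)
Conditions: Mg(OMe)2 (5 equiv), MeOH/THF, 65 °C, under argon; then poured into 1 M HCl at 0 °C, fast extraction, no chromatography
Reagents that add atoms: none
Why: Methoxide adds to the lactone carbonyl of 12 and the ring opens to the magnesium enolate of 13, in which the enoate keeps the ester carbon cis to the chain (2E), the arrangement it had in the ring. Mg2+ binds the 5,7-dioxo unit as a chelated β-diketonate, so the carbanion character sits on the future C4a, the most acidic carbon of the chain. C4a attacks the ester carbonyl (future C8a) in a 6-exo-trig Claisen acylation, methoxide leaves, and enolisation of the two ring ketones aromatises ring A. The closest known reaction type is the alkoxide-induced opening and Claisen cyclisation of 6-(2-oxoalkyl)-2-pyranones, which act as masked 3,5,7-triketo esters, to acylphloroglucinols. No stereocentre is formed and the E enone is not touched. The selectivity needed is Claisen over aldol folding and a single site for the methyl ether: the C7 enol ether makes C8 an sp2 carbon that cannot act as the aldol nucleophile, the 2E geometry holds the ester within reach of C4a, and the methyl group never leaves its oxygen. While the medium is basic the enone is cross-conjugated with magnesium-bound enolate or phenoxide oxygens and is a poor acceptor for methoxide or for the new phenoxides; the cold acid quench is meant to carry 14 quickly through the pH range in which ring C would close.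

Step 8
Reactants: 14 (2E)-3-(4-{2-(benzyloxy)-5-[5,7-bis(benzyloxy)-4-oxo-4H-chromen-2-yl]phenoxy}phenyl)-1-(2,6-dihydroxy-4-methoxyphenyl)prop-2-en-1-one
Product: 15 (2E)-1-[2-(benzyloxy)-6-hydroxy-4-methoxyphenyl]-3-(4-{2-(benzyloxy)-5-[5,7-bis(benzyloxy)-4-oxo-4H-chromen-2-yl]phenoxy}phenyl)prop-2-en-1-one
Conditions: crude 14, BnBr (1.05 equiv), K2CO3 (1.5 equiv), acetone, rt
Reagents that add atoms: benzyl bromide, BrCc1ccccc1
Why: Williamson ether synthesis on one of two equivalent phenols; after the first alkylation the remaining hydroxyl is locked in the hydrogen bond to the ketone and reacts much more slowly. Any material whose ring C has closed early is reopened by carbonate (E1cB) and trapped as the same ether, so the step is convergent.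

Step 9
Reactants: 15 (2E)-1-[2-(benzyloxy)-6-hydroxy-4-methoxyphenyl]-3-(4-{2-(benzyloxy)-5-[5,7-bis(benzyloxy)-4-oxo-4H-chromen-2-yl]phenoxy}phenyl)prop-2-en-1-one
Product: 16 (2S)-5-(benzyloxy)-2-(4-{2-(benzyloxy)-5-[5,7-bis(benzyloxy)-4-oxo-4H-chromen-2-yl]phenoxy}phenyl)-7-methoxy-2,3-dihydro-4H-chromen-4-one
Conditions: N-[3,5-bis(trifluoromethyl)phenyl]-N'-[(9R)-6'-methoxycinchonan-9-yl]thiourea (10–20 mol%), toluene/CH2Cl2, 0 °C → rt
Reagents that add atoms: none
Why: organocatalytic asymmetric intramolecular oxa-Michael addition (6-endo-trig) of a 2'-hydroxychalcone; the quinuclidine nitrogen takes up the phenol proton while the thiourea N–H bonds bind the enone oxygen, so the phenoxide is delivered to one face of C2 inside the ion pair. C2 is set as S by the catalyst alone, and the benzyl ether leaves a single hydrogen-bonded phenol, which keeps the uncatalysed closure slow.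

Step 10
Reactants: 16 (2S)-5-(benzyloxy)-2-(4-{2-(benzyloxy)-5-[5,7-bis(benzyloxy)-4-oxo-4H-chromen-2-yl]phenoxy}phenyl)-7-methoxy-2,3-dihydro-4H-chromen-4-one
Product: 17 (2S)-2-{4-[5-(5,7-dihydroxy-4-oxo-4H-chromen-2-yl)-2-hydroxyphenoxy]phenyl}-5-hydroxy-7-methoxy-2,3-dihydro-4H-chromen-4-one
Conditions: H2 (1 atm), 10% Pd/C, THF/MeOH, rt
Reagents that add atoms: none
Why: hydrogenolysis of four aryl benzyl ethers under neutral conditions, in which C2 cannot epimerise. The C2=C3 bond of ring E (a vinylogous ester) and the O1–C2 bond of ring C react far more slowly than O-benzyl groups, so the reaction is stopped when the last benzyl ether has gone.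

## Compound list

1 | 2',4',6'-trihydroxyacetophenone | CC(=O)c1c(O)cc(O)cc1O | starting material
2 | 1-[2,4-bis(benzyloxy)-6-hydroxyphenyl]ethan-1-one | CC(=O)c1c(O)cc(OCc2ccccc2)cc1OCc1ccccc1 | intermediate
3 | 4-(benzyloxy)-3-hydroxybenzaldehyde | O=Cc1ccc(OCc2ccccc2)c(O)c1 | starting material
4 | (2E)-1-[2,4-bis(benzyloxy)-6-hydroxyphenyl]-3-[4-(benzyloxy)-3-hydroxyphenyl]prop-2-en-1-one | O=C(/C=C/c1ccc(OCc2ccccc2)c(O)c1)c1c(O)cc(OCc2ccccc2)cc1OCc1ccccc1 | intermediate
5 | 5,7-bis(benzyloxy)-2-[4-(benzyloxy)-3-hydroxyphenyl]-4H-chromen-4-one | O=c1cc(-c2ccc(OCc3ccccc3)c(O)c2)oc2cc(OCc3ccccc3)cc(OCc3ccccc3)c12 | intermediate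
6 | 4-fluorobenzaldehyde | O=Cc1ccc(F)cc1 | starting material
7 | 4-{2-(benzyloxy)-5-[5,7-bis(benzyloxy)-4-oxo-4H-chromen-2-yl]phenoxy}benzaldehyde | O=Cc1ccc(Oc2cc(-c3cc(=O)c4c(OCc5ccccc5)cc(OCc5ccccc5)cc4o3)ccc2OCc2ccccc2)cc1 | intermediate
8 | diethyl {2-[methoxy(methyl)amino]-2-oxoethyl}phosphonate | CCOP(=O)(CC(=O)N(C)OC)OCC | starting material
9 | (2E)-3-(4-{2-(benzyloxy)-5-[5,7-bis(benzyloxy)-4-oxo-4H-chromen-2-yl]phenoxy}phenyl)-N-methoxy-N-methylprop-2-enamide | CON(C)C(=O)/C=C/c1ccc(Oc2cc(-c3cc(=O)c4c(OCc5ccccc5)cc(OCc5ccccc5)cc4o3)ccc2OCc2ccccc2)cc1 | intermediate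
10 | 4-methoxy-6-methyl-2H-pyran-2-one | COc1cc(=O)oc(C)c1 | starting material
11 | [(4-methoxy-2-oxo-2H-pyran-6-yl)methyl]lithium | [Li]Cc1cc(OC)cc(=O)o1 | intermediate
12 | 6-[(3E)-4-(4-{2-(benzyloxy)-5-[5,7-bis(benzyloxy)-4-oxo-4H-chromen-2-yl]phenoxy}phenyl)-2-oxobut-3-en-1-yl]-4-methoxy-2H-pyran-2-one | COc1cc(=O)oc(CC(=O)/C=C/c2ccc(Oc3cc(-c4cc(=O)c5c(OCc6ccccc6)cc(OCc6ccccc6)cc5o4)ccc3OCc3ccccc3)cc2)c1 | intermediate
13 | methyl (2E,8E)-9-(4-{2-(benzyloxy)-5-[5,7-bis(benzyloxy)-4-oxo-4H-chromen-2-yl]phenoxy}phenyl)-3-methoxy-5,7-dioxonona-2,8-dienoate (present as its magnesium enolate) | COC(=O)/C=C(/OC)CC(=O)CC(=O)/C=C/c1ccc(Oc2cc(-c3cc(=O)c4c(OCc5ccccc5)cc(OCc5ccccc5)cc4o3)ccc2OCc2ccccc2)cc1 | intermediate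
14 | (2E)-3-(4-{2-(benzyloxy)-5-[5,7-bis(benzyloxy)-4-oxo-4H-chromen-2-yl]phenoxy}phenyl)-1-(2,6-dihydroxy-4-methoxyphenyl)prop-2-en-1-one | COc1cc(O)c(C(=O)/C=C/c2ccc(Oc3cc(-c4cc(=O)c5c(OCc6ccccc6)cc(OCc6ccccc6)cc5o4)ccc3OCc3ccccc3)cc2)c(O)c1 | intermediate
15 | (2E)-1-[2-(benzyloxy)-6-hydroxy-4-methoxyphenyl]-3-(4-{2-(benzyloxy)-5-[5,7-bis(benzyloxy)-4-oxo-4H-chromen-2-yl]phenoxy}phenyl)prop-2-en-1-one | COc1cc(O)c(C(=O)/C=C/c2ccc(Oc3cc(-c4cc(=O)c5c(OCc6ccccc6)cc(OCc6ccccc6)cc5o4)ccc3OCc3ccccc3)cc2)c(OCc2ccccc2)c1 | intermediate
16 | (2S)-5-(benzyloxy)-2-(4-{2-(benzyloxy)-5-[5,7-bis(benzyloxy)-4-oxo-4H-chromen-2-yl]phenoxy}phenyl)-7-methoxy-2,3-dihydro-4H-chromen-4-one | COc1cc(OCc2ccccc2)c2c(c1)O[C@H](c1ccc(Oc3cc(-c4cc(=O)c5c(OCc6ccccc6)cc(OCc6ccccc6)cc5o4)ccc3OCc3ccccc3)cc1)CC2=O | intermediate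
17 | (2S)-2-{4-[5-(5,7-dihydroxy-4-oxo-4H-chromen-2-yl)-2-hydroxyphenoxy]phenyl}-5-hydroxy-7-methoxy-2,3-dihydro-4H-chromen-4-one | COc1cc(O)c2c(c1)O[C@H](c1ccc(Oc3cc(-c4cc(=O)c5c(O)cc(O)cc5o4)ccc3O)cc1)CC2=O | target

## Step count and least certain steps

Total: 10 steps. Longest linear sequence: 10 steps (1 to 17); 3, 6, 8 and 10 are bought and enter this line directly. 2 is also an article of commerce, and buying it would take one step off both counts.

In the names below Ar* stands for the 4-{2-(benzyloxy)-5-[5,7-bis(benzyloxy)-4-oxo-4H-chromen-2-yl]phenoxy}phenyl group.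

Step 7 (key step). The most likely failure is early oxa-Michael closure of ring C, in the basic medium or while the mixture passes through neutral pH at the quench. A 2',6'-dihydroxychalcone always has one phenol free to add to the enone, so racemic closed material would replace 14. Step 8 should reopen such material, but stalling at the open-chain ester 13, addition of methoxide to the enone or cleavage of ring E by methoxide would not be repaired. Fallback: ring A is bought instead of built. The way sets out from 7. Purchased 1-(2,6-dihydroxy-4-methoxyphenyl)ethan-1-one F1 is monobenzylated (BnBr, K2CO3, acetone, rt) to 1-[2-(benzyloxy)-6-hydroxy-4-methoxyphenyl]ethan-1-one F2. F2 is condensed with 7 (KOH, EtOH/THF, rt, Claisen–Schmidt) and the route is rejoined at 15.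

Step 9. Poor facial selectivity and slow turnover are the main risks, because an unactivated enone binds the thiourea through one carbonyl only. Enantiopurity may also be eroded by retro-oxa-Michael reopening under the basic catalyst. Fallback: resolution with recycling. From 15, closure with NaOAc in EtOH/THF at reflux gives racemic 5-(benzyloxy)-7-methoxy-2-Ar*-2,3-dihydro-4H-chromen-4-one F3. Preparative chromatography on a chiral stationary phase (amylose tris(3,5-dimethylphenylcarbamate)) separates 16 from (2R)-5-(benzyloxy)-7-methoxy-2-Ar*-2,3-dihydro-4H-chromen-4-one F4. F4 is reopened to 15 with KOH in MeOH/THF and sent round again; the route is rejoined at 16.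

Step 6. Conjugate addition of 11 to the cinnamoyl amide or to C2 of ring E, incomplete lateral lithiation with competing ring metalation, and precipitation of 9 at −78 °C are the likely failures. Fallback: aldol addition and oxidation in place of acylation. From 7, Wittig olefination with (triphenylphosphoranylidene)acetaldehyde (toluene/THF, 80 °C) gives (2E)-3-Ar*-prop-2-enal F5. Addition of 11 (from 10 and LiN(i-Pr)2, THF, −78 °C) to the aldehyde gives racemic 6-[(3E)-2-hydroxy-4-Ar*-but-3-en-1-yl]-4-methoxy-2H-pyran-2-one F6. Oxidation of the allylic alcohol with MnO2 in CH2Cl2 rejoins the route at 12.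

Step 3. Loss of the benzyl group on the oxygen peri to the carbonyl through HI formed in the flask, and iodination of the electron-rich ring that carries the free phenol, are the likely side processes. Fallback: closure and dehydrogenation are separated and iodine is left out. From 4, NaOAc in EtOH at reflux gives racemic 5,7-bis(benzyloxy)-2-[4-(benzyloxy)-3-hydroxyphenyl]-2,3-dihydro-4H-chromen-4-one F7. Aerobic dehydrogenation with Pd(OCOCF3)2 (5 mol%, divalent palladium), DMSO (10 mol%) and O2 in AcOH at 80 °C rejoins the route at 5.

Step 10. Over-reduction, either saturation of C2=C3 of ring E or hydrogenolytic cleavage of the benzylic O1–C2 bond of ring C, may occur. Incomplete debenzylation is also possible because partly deprotected material is poorly soluble. Fallback: Lewis-acid cleavage in place of hydrogenolysis. From 16, BCl3 with pentamethylbenzene as cation scavenger in CH2Cl2 at −78 °C removes the four benzyl ethers and should leave the C7 methyl ether, which is not peri to a carbonyl; the route is rejoined at 17 and no new compound is made on this way (F0).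

## Further compounds

F1 | step 7 | 1-(2,6-dihydroxy-4-methoxyphenyl)ethan-1-one | CC(=O)c1c(O)cc(OC)cc1O
F2 | step 7 | 1-[2-(benzyloxy)-6-hydroxy-4-methoxyphenyl]ethan-1-one | CC(=O)c1c(O)cc(OC)cc1OCc1ccccc1
F3 | step 9 | racemic 5-(benzyloxy)-2-(4-{2-(benzyloxy)-5-[5,7-bis(benzyloxy)-4-oxo-4H-chromen-2-yl]phenoxy}phenyl)-7-methoxy-2,3-dihydro-4H-chromen-4-one | COc1cc(OCc2ccccc2)c2c(c1)OC(c1ccc(Oc3cc(-c4cc(=O)c5c(OCc6ccccc6)cc(OCc6ccccc6)cc5o4)ccc3OCc3ccccc3)cc1)CC2=O
F4 | step 9 | (2R)-5-(benzyloxy)-2-(4-{2-(benzyloxy)-5-[5,7-bis(benzyloxy)-4-oxo-4H-chromen-2-yl]phenoxy}phenyl)-7-methoxy-2,3-dihydro-4H-chromen-4-one | COc1cc(OCc2ccccc2)c2c(c1)O[C@@H](c1ccc(Oc3cc(-c4cc(=O)c5c(OCc6ccccc6)cc(OCc6ccccc6)cc5o4)ccc3OCc3ccccc3)cc1)CC2=O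
F5 | step 6 | (2E)-3-(4-{2-(benzyloxy)-5-[5,7-bis(benzyloxy)-4-oxo-4H-chromen-2-yl]phenoxy}phenyl)prop-2-enal | O=C/C=C/c1ccc(Oc2cc(-c3cc(=O)c4c(OCc5ccccc5)cc(OCc5ccccc5)cc4o3)ccc2OCc2ccccc2)cc1
F6 | step 6 | racemic 6-[(3E)-4-(4-{2-(benzyloxy)-5-[5,7-bis(benzyloxy)-4-oxo-4H-chromen-2-yl]phenoxy}phenyl)-2-hydroxybut-3-en-1-yl]-4-methoxy-2H-pyran-2-one | COc1cc(=O)oc(CC(O)/C=C/c2ccc(Oc3cc(-c4cc(=O)c5c(OCc6ccccc6)cc(OCc6ccccc6)cc5o4)ccc3OCc3ccccc3)cc2)c1
F7 | step 3 | racemic 5,7-bis(benzyloxy)-2-[4-(benzyloxy)-3-hydroxyphenyl]-2,3-dihydro-4H-chromen-4-one | O=C1CC(c2ccc(OCc3ccccc3)c(O)c2)Oc2cc(OCc3ccccc3)cc(OCc3ccccc3)c12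
F0 | step 10 | none | none
A1 | alternative 1 | (2S)-2-{4-[2-(benzyloxy)-5-(1,3-dioxolan-2-yl)phenoxy]phenyl}-5,7-dimethoxy-2,3-dihydro-4H-chromen-4-one | COc1cc(OC)c2c(c1)O[C@H](c1ccc(Oc3cc(C4OCCO4)ccc3OCc3ccccc3)cc1)CC2=O
A2 | alternative 1 | (3S)-3-{4-[2-(benzyloxy)-5-(1,3-dioxolan-2-yl)phenoxy]phenyl}-3-(2-bromo-3,5-dimethoxyphenoxy)propanoic acid | COc1cc(OC)c(Br)c(c1)O[C@@H](CC(=O)O)c1ccc(Oc2cc(C3OCCO3)ccc2OCc2ccccc2)cc1
A3 | alternative 2 | 2-[4-(benzyloxy)-3-(4-bromophenoxy)phenyl]-5,7-dihydroxy-4H-chromen-4-one | O=c1cc(-c2ccc(OCc3ccccc3)c(Oc3ccc(Br)cc3)c2)oc2cc(O)cc(O)c12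
A4 | alternative 2 | 6-{4-[4-(benzyloxy)-3-(4-bromophenoxy)phenyl]-2,4-dioxobutyl}-4-hydroxy-2H-pyran-2-one | O=C(CC(=O)Cc1cc(O)cc(=O)o1)c1ccc(OCc2ccccc2)c(Oc2ccc(Br)cc2)c1
A5 | alternative 3 | tert-butyl (2S,3R)-5-(benzyloxy)-2-(4-{2-(benzyloxy)-5-[5,7-bis(benzyloxy)-4-oxo-4H-chromen-2-yl]phenoxy}phenyl)-7-methoxy-4-oxo-3,4-dihydro-2H-chromene-3-carboxylate (2,3-trans) | COc1cc(OCc2ccccc2)c2c(c1)O[C@H](c1ccc(Oc3cc(-c4cc(=O)c5c(OCc6ccccc6)cc(OCc6ccccc6)cc5o4)ccc3OCc3ccccc3)cc1)[C@@H](C(=O)OC(C)(C)C)C2=O
A6 | alternative 3 | tert-butyl 2-[2-(benzyloxy)-6-hydroxy-4-methoxybenzoyl]-3-(4-{2-(benzyloxy)-5-[5,7-bis(benzyloxy)-4-oxo-4H-chromen-2-yl]phenoxy}phenyl)prop-2-enoate (alkene geometry not fixed) | COc1cc(O)c(C(=O)C(=Cc2ccc(Oc3cc(-c4cc(=O)c5c(OCc6ccccc6)cc(OCc6ccccc6)cc5o4)ccc3OCc3ccccc3)cc2)C(=O)OC(C)(C)C)c(OCc2ccccc2)c1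
A7 | alternative 3 | tert-butyl 3-[2-(benzyloxy)-6-hydroxy-4-methoxyphenyl]-3-oxopropanoate | COc1cc(O)c(C(=O)CC(=O)OC(C)(C)C)c(OCc2ccccc2)c1
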